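The data stem from a simulated flask with made-up constants; noise was put on by code.

The process chemist has one coupling and four vessels, and wants the one that delivers the most target.

| flask | starting material | coupling partner | remark | time |
|---|---|---|---|---|
| red | 0.50 M | 1 equiv | run made earlier |  |
| grey | 0.75 M | 1 equiv | run made earlier |  |
| north-east | 0.50 M | 1.00 equiv | one stirred flow tank at steady state, fed with the mixture as stated, mean residence time 2.5 h |  |
| north-west | 0.50 M | 1.00 equiv (fed, over 1.25 h) | all but coupling partner at the start; coupling partner goes in evenly over 1.25 h, the run ends at 2.5 h | 2.5 h |
| east | 0.50 M | 1.00 equiv | everything together in a closed stirred flask, run for 2.5 h | 2.5 h |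
| north | 0.50 M | 1.00 equiv | a single well-mixed tank run continuously and read at steady state, 12.5 h in it on average |  |

red run (percent of the starting material charged)

| time / h | target / % | starting material / % |
|---|---|---|
| 0.417 | 7.1 | 93.4 |
| 0.833 | 13.7 | 86.6 |
| 1.33 | 20.7 | 79.2 |
| 1.50 | 22.5 | 76.9 |
| 2.00 | 28.3 | 71.7 |
| 2.50 | 33.5 | 66.2 |

grey run (percent of the starting material charged)

| time / min | target / % | starting material / % |
|---|---|---|
| 4.00 | 0.7 | 98.1 |
| 6.00 | 2.0 | 98.2 |
| 10.0 | 3.9 | 96.1 |
| 15.0 | 4.6 | 94.2 |
| 25.0 | 8.1 | 90.9 |
| 50.0 | 15.8 | 83.9 |

(scatter of a reading: 0.5 percentage points)

1. the set-up with the highest amount of target at the outlet or at the end, in percent of the starting material put in ("none" if the first two lie within 2 percentage points) (north-east / north-west / east / north / none)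
2. amount of target at the outlet or at the end, in percent of the starting material put in, north-east
3. amount of target at the outlet or at the end, in percent of the starting material put in, north-west
4. amount of target at the outlet or at the end, in percent of the starting material put in, east
5. amount of target at the outlet or at the end, in percent of the starting material put in, north

- the stated concentrations are those of everything mixed, before any reaction; amounts are the same in each set-up
- the feed brings no volume worth counting
- the earlier runs were made in a closed, stirred flask

Target and starting material add up to about 100% in the red and grey runs, and these equimolar charges keep c(starting material) equal to c(coupling partner), so the reckoning follows L, the fraction of starting material left. If L falls as κ times L to the power 1.5, the closed-flask integral gives κ as 2(L to the power −0.5, minus 1) divided by time. The last red reading gives κ, the fraction-left rate constant at the red concentration, as 0.183 h⁻¹. The last grey reading gives 0.220 h⁻¹, a ratio of 1.20 against the 1.22 expected from the square root of the concentration ratio, so the readings fit an overall reaction order of 1.5.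

The east recipe repeats the red run, so east should read about 33.5%. A steady tank works at its outlet L, so there the fraction lost equals κτ times L to the power 1.5. With κτ of 0.458 the north-east tank holds L at 72.0%, and with 2.29 the north tank holds it at 40.6%. My own reckoning therefore gives 28.0% of target for north-east and 59.4% for north, which leads because its 12.5 h is longer than the 2.5 h of the other set-ups. Dosing in the north-west flask makes the two concentrations unequal, so this equal-concentration rule gives no number for it.

The forecast chose north, with 28% for north-east, 28% for north-west, 33.5% for east and 59% for north, on the ground that “North is clearly best, because of its long residence time.”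

The simulation gives 27.8% for north-east, 29.1% for north-west, 33.5% for east and 59.1% for north, so the best set-up is north.

    starting material + coupling partner → target, rate k1*[starting material]*[coupling partner]^0.5 (k = 0.00427 M⁻⁰·⁵ min⁻¹)

North stands 26 percentage points above east against a margin of 2 points, with c(starting material) and c(coupling partner) both at 0.204 M in its tank. At three times the north-east residence time, κ of 0.183 h⁻¹ makes κτ 1.37, and the balance gives L of 50.6%, so 49.4% of target, where that north-east tank gives 49.2%.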